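A direct plan would buy the benzene ring and close the pyran ring last.
It would take C2 and the side chain from (E,7R,11R)-phytol (Sharpless epoxidation, hydride opening, iodination) as the γ-iodo tertiary alcohol A1. A1 would be joined to the benzyl-protected bromocresol A2 by Ni-catalysed reductive coupling to give A3. A3 would be brominated to A4, O1–C8a closed by Pd-catalysed etherification to A5, and the benzyl group removed.
Its weakest step would be the bromination of A3. Bromine would have to enter the one position between the methyl group and the alkyl chain, while both positions ortho to the benzyloxy group are also activated and less hindered, so the site of the later ring closure would be left to chance.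
The second would be the Pd-catalysed aryl–O coupling of A4. A tertiary alkoxide with an electron-rich, doubly ortho-substituted aryl bromide would be the hardest case for C–O reductive elimination, and hydrodebromination or dehydration would consume the most precious material.
The third would be the poor return on steps. Benzylation, bromination and debenzylation would add no atom of the target, and the reductive coupling of unprotected A1 would compete with its reduction and dimerisation and would need A2 in excess.

**Plan of the new route**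
Feature used: on the benzene ring O1 (at C8a) and the hydroxyl group (at C6) are para, C5 and C7 carry hydrogen, and C8 carries methyl. This is exactly the pattern assembled by an alkoxy(isopropenyl)carbene of chromium, a terminal alkyne and one CO ligand. The pyran atoms O1–C2–C3–C4 already tie C8a to C4a and serve as a built-in tether.
The retrosynthesis cuts C8a–C4a, C5–C6 and C6–C7 in one operation. This opens both rings and leads to an open-chain chromium carbene complex, in which C6 and its oxygen are a CO ligand.
The complex is cut at O1–C8a into a tertiary alkynol and an isopropenyl acylchromate. The alkynol is cut at C4–C4a into acetylide and a C20 tosylate from phytol; a Sharpless epoxidation sets C2, and phytol brings C4' and C8'.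
Ring order: no ring is bought. In the key step the pyran ring closes first (alkyne insertion) and the benzene ring directly afterwards (CO insertion, electrocyclisation).
The arene is formed with all four substituents in place, so there is no arene halogenation, no aryl–O cross-coupling and no phenol protecting group, and the C2–O bond is never broken.

Key step: step 7

Assumption: commercial natural phytol is (7R,11R) and E-rich; material derived from the Z isomer is removed by chromatography of epoxy alcohol 2.

## Route

Step 1
Reactants: 1 (2E,7R,11R)-phytol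
Product: 2 [(2R,3R)-3-methyl-3-[(4R,8R)-4,8,12-trimethyltridecyl]oxiran-2-yl]methanol
Conditions: Ti(OiPr)4 (10 mol%), D-(–)-DET (12 mol%), t-BuOOH, 4 Å MS, CH2Cl2, –20 °C
Reagents that add atoms: tert-butyl hydroperoxide, CC(C)(C)OO
Why: Sharpless asymmetric epoxidation of an E-trisubstituted allylic alcohol; D-(–)-tartrate directs oxygen to the face that makes the fully substituted epoxide carbon (future C2, its oxygen the future O1) R.

Step 2
Reactants: 2 [(2R,3R)-3-methyl-3-[(4R,8R)-4,8,12-trimethyltridecyl]oxiran-2-yl]methanol
Product: 3 (3R,7R,11R)-3,7,11,15-tetramethylhexadecane-1,3-diol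
Conditions: Red-Al, THF, 0 °C to rt; aq. Rochelle salt
Reagents that add atoms: none
Why: Hydroxyl-directed hydride opening of a 2,3-epoxy alcohol delivers hydride to the secondary carbon and leaves the tertiary C–O bond, and with it the stereocentre, untouched.

Step 3
Reactants: 3 (3R,7R,11R)-3,7,11,15-tetramethylhexadecane-1,3-diol
Product: 4 (3R,7R,11R)-3-hydroxy-3,7,11,15-tetramethylhexadecyl 4-methylbenzenesulfonate
Conditions: TsCl (1.1 equiv), Et3N, DMAP (cat.), CH2Cl2, 0 °C
Reagents that add atoms: 4-toluenesulfonyl chloride, Cc1ccc(cc1)S(=O)(=O)Cl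
Why: Sulfonylation is selective for the unhindered primary alcohol; the tertiary carbinol does not react and keeps its configuration.

Step 4
Reactants: 4 (3R,7R,11R)-3-hydroxy-3,7,11,15-tetramethylhexadecyl 4-methylbenzenesulfonate
Product: 5 (5R,9R,13R)-5,9,13,17-tetramethyloctadec-1-yn-5-ol
Conditions: LiC≡CH·H2NCH2CH2NH2 (3 equiv), DMSO, rt
Reagents that add atoms: lithium acetylide ethylenediamine complex, [Li+].[C-]#C.NCCN
Why: SN2 alkylation of acetylide at the primary tosylate forms C4–C4a; in DMSO acetylide is a weaker base than a tertiary alkoxide, so the hydroxyl group should stay protonated and the slow 4-exo-tet closure should not compete.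

Step 5
Reactants: 6 2-bromopropene; 7 hexacarbonylchromium
Product: 10 tetramethylammonium pentacarbonyl(2-methyl-1-oxidoprop-2-en-1-ylidene)chromate, via isopropenyllithium 8 (not isolated), via lithium acylchromate 9 (not isolated)
Conditions: t-BuLi (2 equiv), Et2O, –78 °C; Cr(CO)6, Et2O, 0 °C to rt; Me4NBr, H2O, extraction into CH2Cl2
Reagents that add atoms: tetramethylammonium bromide, C[N+](C)(C)C.[Br-]
Why: Fischer carbene route: the vinyllithium from halogen–lithium exchange adds to a CO ligand of Cr(CO)6, and cation metathesis gives the storable tetramethylammonium acylchromate.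

Step 6
Reactants: 10 tetramethylammonium pentacarbonyl(2-methyl-1-oxidoprop-2-en-1-ylidene)chromate; 5 (5R,9R,13R)-5,9,13,17-tetramethyloctadec-1-yn-5-ol
Product: 12 pentacarbonyl{2-methyl-1-[(5R,9R,13R)-5,9,13,17-tetramethyloctadec-1-yn-5-yloxy]prop-2-en-1-ylidene}chromium, via pivaloyloxycarbene complex 11 (not isolated)
Conditions: 10 (1.5 equiv), t-BuCOCl (1.5 equiv), CH2Cl2, –40 °C; then 5 (ca. 1 M), –40 to –5 °C; cold chromatography under Ar
Reagents that add atoms: pivaloyl chloride, CC(C)(C)C(=O)Cl (its atoms stand in 11 only, not in 12)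
Why: Proposed new method: O-acylation of the acylchromate gives the pivaloyloxycarbene complex 11, whose carbene carbon behaves like the carbonyl carbon of a mixed anhydride, and addition of the alcohol followed by loss of pivalic acid forms O1–C8a without touching the C–O bond of the carbinol, so C2 stays R; the closest known reaction type is the alcoholysis of acyloxycarbene chromium complexes with primary and hindered secondary (menthol-type) alcohols, and a tertiary alcohol should only react more slowly, which the more persistent and acyl-shielded pivaloyloxy complex, its use in excess and the high concentration are meant to offset.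

Step 7
Reactants: 12 pentacarbonyl{2-methyl-1-[(5R,9R,13R)-5,9,13,17-tetramethyloctadec-1-yn-5-yloxy]prop-2-en-1-ylidene}chromium
Product: 15 (2R,4'R,8'R)-δ-tocopherol, via dienylketene chromium complex 13 (not isolated), via tricarbonylchromium arene complex 14 (not isolated)
Conditions: THF (0.005 M), 55 °C, Ar; then MeCN, 70 °C, Ar
Reagents that add atoms: none
Why: Loss of one cis CO from 12 lets the tethered alkyne bind to chromium and insert into the Cr=C8a bond (C8a–C4a), CO migrates to the new carbene carbon C5 (C5–C6) to give the η4-dienylketene 13, 6π-electrocyclisation joins C6 to C7, tautomerisation gives the phenol as its Cr(CO)3 complex 14, and acetonitrile removes the metal without an oxidant that would attack the hydroquinone monoether. The closest known reaction type is the intramolecular Dötz benzannulation of alkoxycarbene chromium complexes that carry the alkyne on the carbene oxygen. The pyran ring closes first in a 6-exo-dig insertion and the benzene ring second by CO insertion and 6π closure, for which the new ring holds C5 and the isopropenyl group cis on the C4a=C8a double bond. No stereocentre is formed; the C2–O1 bond is never broken, so C2 stays R, and C4' and C8' are remote. The step needs the alkyne to insert against the innate orientation of terminal alkynes (substituted carbon next to the CO-derived carbon), and the three-carbon tether C2–C3–C4 secures this because the innate mode would demand a four-atom bridge across meta positions. High dilution and the gem-disubstituted C2 should favour the intramolecular path, and an alkenyl(alkoxy)carbene of chromium in THF should favour the phenol over five-membered-ring products.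

## Compound list
(In the SMILES of the chromium complexes, the CO ligands and π-bound ligands are written as separate fragments.)

1 | (2E,7R,11R)-phytol | CC(C)CCC[C@@H](C)CCC[C@@H](C)CCC/C(C)=C/CO | starting material
2 | [(2R,3R)-3-methyl-3-[(4R,8R)-4,8,12-trimethyltridecyl]oxiran-2-yl]methanol | OC[C@H]1O[C@]1(C)CCC[C@H](C)CCC[C@H](C)CCCC(C)C | intermediate
3 | (3R,7R,11R)-3,7,11,15-tetramethylhexadecane-1,3-diol | OCC[C@](C)(O)CCC[C@H](C)CCC[C@H](C)CCCC(C)C | intermediate
4 | (3R,7R,11R)-3-hydroxy-3,7,11,15-tetramethylhexadecyl 4-methylbenzenesulfonate | Cc1ccc(cc1)S(=O)(=O)OCC[C@](C)(O)CCC[C@H](C)CCC[C@H](C)CCCC(C)C | intermediate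
5 | (5R,9R,13R)-5,9,13,17-tetramethyloctadec-1-yn-5-ol | C#CCC[C@](C)(O)CCC[C@H](C)CCC[C@H](C)CCCC(C)C | intermediate
6 | 2-bromopropene | C=C(C)Br | starting material
7 | hexacarbonylchromium | [Cr].[C-]#[O+].[C-]#[O+].[C-]#[O+].[C-]#[O+].[C-]#[O+].[C-]#[O+] | starting material
8 | isopropenyllithium (prop-1-en-2-yllithium) | [Li]C(C)=C | intermediate
9 | lithium pentacarbonyl(2-methyl-1-oxidoprop-2-en-1-ylidene)chromate | [Li+].C=C(C)C([O-])=[Cr].[C-]#[O+].[C-]#[O+].[C-]#[O+].[C-]#[O+].[C-]#[O+] | intermediate
10 | tetramethylammonium pentacarbonyl(2-methyl-1-oxidoprop-2-en-1-ylidene)chromate | C[N+](C)(C)C.C=C(C)C([O-])=[Cr].[C-]#[O+].[C-]#[O+].[C-]#[O+].[C-]#[O+].[C-]#[O+] | intermediate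
11 | pentacarbonyl[2-methyl-1-(pivaloyloxy)prop-2-en-1-ylidene]chromium | C=C(C)C(=[Cr])OC(=O)C(C)(C)C.[C-]#[O+].[C-]#[O+].[C-]#[O+].[C-]#[O+].[C-]#[O+] | intermediate
12 | pentacarbonyl{2-methyl-1-[(5R,9R,13R)-5,9,13,17-tetramethyloctadec-1-yn-5-yloxy]prop-2-en-1-ylidene}chromium | C=C(C)C(=[Cr])O[C@](C)(CCC[C@H](C)CCC[C@H](C)CCCC(C)C)CCC#C.[C-]#[O+].[C-]#[O+].[C-]#[O+].[C-]#[O+].[C-]#[O+] | intermediate
13 | tricarbonyl(η4-2-{(6R)-6-methyl-2-(prop-1-en-2-yl)-6-[(4R,8R)-4,8,12-trimethyltridecyl]-5,6-dihydro-4H-pyran-3-yl}ethenone)chromium | C=C(C)C1=C(C=C=O)CC[C@@](C)(CCC[C@H](C)CCC[C@H](C)CCCC(C)C)O1.[Cr].[C-]#[O+].[C-]#[O+].[C-]#[O+] | intermediate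
14 | tricarbonyl[η6-(2R,4'R,8'R)-δ-tocopherol]chromium (metal on either arene face) | Cc1cc(O)cc2c1O[C@](C)(CCC[C@H](C)CCC[C@H](C)CCCC(C)C)CC2.[Cr].[C-]#[O+].[C-]#[O+].[C-]#[O+] | intermediate
15 | (2R,4'R,8'R)-δ-tocopherol | Cc1cc(O)cc2c1O[C@](C)(CCC[C@H](C)CCC[C@H](C)CCCC(C)C)CC2 | target

## Step count and risks
Total steps: 7.
Longest linear sequence: 6 (steps 1, 2, 3, 4, 6, 7); step 5 is a one-step branch.

**Step 6 (Proposed new method).** Addition of the hindered tertiary alcohol to the carbene carbon may be slower than thermal decay of the acyloxycarbene complex, or acyl transfer to the alcohol may take over. The fallback uses known reaction types only and runs from 5 back to 15. It makes the hindered O1–C8a bond intramolecularly and the pyran ring first.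
- (CO)5Cr(THF), made by irradiating Cr(CO)6 in THF, turns the terminal alkyne of 5 into a chromium vinylidene. The tertiary hydroxyl group traps it to give the cyclic 2-oxacyclohexylidene chromium complex F1.
- Deprotonation at C4a (n-BuLi, THF, –78 °C) and reaction with Eschenmoser's salt give the Mannich base complex F2. This loses dimethylamine on silica gel to give the α-methylene carbene complex F3.
- Dötz benzannulation of F3 with 1-(trimethylsilyl)propyne (THF, 55 °C; then MeCN) should place the larger silyl group next to the CO-derived carbon C6 and the methyl group at C8. This gives 7-(trimethylsilyl)-δ-tocopherol F4.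
- The C7–Si bond, which is not in the target, is then cleaved by protodesilylation (CF3CO2H, CH2Cl2, 0 °C) to give 15.

**Step 7 (key step).** Three processes may compete: intermolecular alkyne insertion (oligomerisation), loss of the tertiary alkyl group from the carbene oxygen by elimination before the alkyne inserts, and ring closure without CO insertion. The fallback runs from 5 back to 15, is free of chromium, and makes the two rings in separate stages.
- Tungsten-catalysed endo-cycloisomerisation of 5 (W(CO)6 cat., DABCO, THF, hν) gives the 2,2-disubstituted dihydropyran F5.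
- Lithiation at C8a (t-BuLi, THF), transmetalation (ZnCl2) and Negishi coupling with 2-bromopropene (Pd(PPh3)4) give the isopropenyl dihydropyran F6.
- Diels–Alder reaction with but-3-yn-2-one (toluene, 80 °C), in which the enol-ether terminus C4a should bond to the unsubstituted alkyne carbon, gives the acetyl cyclohexadiene F7.
- DDQ (benzene, rt) aromatises F7 to the 6-acetylchroman F8 before any free phenol is present.
- Baeyer–Villiger oxidation (mCPBA, CH2Cl2, aryl migration) gives δ-tocopheryl acetate F9, and methanolysis (K2CO3, MeOH) gives 15.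

**Step 4.** Deprotonation of the tertiary hydroxyl group followed by four-membered ring closure onto the tosylate, or E2 elimination, may compete with substitution. The fallback runs from 2 back to 5 and keeps the oxygen masked as the epoxide while C4–C4a is made.
- Tosylation of 2 (TsCl, Et3N, DMAP, CH2Cl2) gives the epoxy tosylate F10.
- Lithium acetylide–ethylenediamine (DMSO, rt) displaces the primary tosylate to give the epoxy alkyne F11.
- LiEt3BH (THF, 0 °C) opens the trisubstituted epoxide at its less substituted carbon to give 5, with the C–O bond at the quaternary centre intact.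

## Further compounds
F1 | step 6 | pentacarbonyl{(6R)-6-methyl-6-[(4R,8R)-4,8,12-trimethyltridecyl]oxan-2-ylidene}chromium | [Cr]=C1CCC[C@@](C)(CCC[C@H](C)CCC[C@H](C)CCCC(C)C)O1.[C-]#[O+].[C-]#[O+].[C-]#[O+].[C-]#[O+].[C-]#[O+]
F2 | step 6 | pentacarbonyl{(6R)-3-[(dimethylamino)methyl]-6-methyl-6-[(4R,8R)-4,8,12-trimethyltridecyl]oxan-2-ylidene}chromium (C3 epimers) | [Cr]=C1C(CN(C)C)CC[C@@](C)(CCC[C@H](C)CCC[C@H](C)CCCC(C)C)O1.[C-]#[O+].[C-]#[O+].[C-]#[O+].[C-]#[O+].[C-]#[O+]
F3 | step 6 | pentacarbonyl{(6R)-6-methyl-3-methylidene-6-[(4R,8R)-4,8,12-trimethyltridecyl]oxan-2-ylidene}chromium | [Cr]=C1C(=C)CC[C@@](C)(CCC[C@H](C)CCC[C@H](C)CCCC(C)C)O1.[C-]#[O+].[C-]#[O+].[C-]#[O+].[C-]#[O+].[C-]#[O+]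
F4 | step 6 | (2R,4'R,8'R)-7-(trimethylsilyl)-δ-tocopherol | Cc1c([Si](C)(C)C)c(O)cc2c1O[C@](C)(CCC[C@H](C)CCC[C@H](C)CCCC(C)C)CC2
F5 | step 7 | (2R)-2-methyl-2-[(4R,8R)-4,8,12-trimethyltridecyl]-3,4-dihydro-2H-pyran | C1=CCC[C@@](C)(CCC[C@H](C)CCC[C@H](C)CCCC(C)C)O1
F6 | step 7 | (2R)-2-methyl-6-(prop-1-en-2-yl)-2-[(4R,8R)-4,8,12-trimethyltridecyl]-3,4-dihydro-2H-pyran | C=C(C)C1=CCC[C@@](C)(CCC[C@H](C)CCC[C@H](C)CCCC(C)C)O1
F7 | step 7 | 1-{(2R)-2,8-dimethyl-2-[(4R,8R)-4,8,12-trimethyltridecyl]-3,4,4a,7-tetrahydro-2H-chromen-6-yl}ethanone (C4a epimers) | CC(=O)C1=CC2CC[C@@](C)(CCC[C@H](C)CCC[C@H](C)CCCC(C)C)OC2=C(C)C1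
F8 | step 7 | 1-{(2R)-2,8-dimethyl-2-[(4R,8R)-4,8,12-trimethyltridecyl]chroman-6-yl}ethanone | CC(=O)c1cc(C)c2c(c1)CC[C@@](C)(CCC[C@H](C)CCC[C@H](C)CCCC(C)C)O2
F9 | step 7 | (2R,4'R,8'R)-δ-tocopheryl acetate | CC(=O)Oc1cc(C)c2c(c1)CC[C@@](C)(CCC[C@H](C)CCC[C@H](C)CCCC(C)C)O2
F10 | step 4 | [(2R,3R)-3-methyl-3-[(4R,8R)-4,8,12-trimethyltridecyl]oxiran-2-yl]methyl 4-methylbenzenesulfonate | Cc1ccc(cc1)S(=O)(=O)OC[C@H]1O[C@]1(C)CCC[C@H](C)CCC[C@H](C)CCCC(C)C
F11 | step 4 | (2R,3R)-2-methyl-3-(prop-2-yn-1-yl)-2-[(4R,8R)-4,8,12-trimethyltridecyl]oxirane | C#CC[C@H]1O[C@]1(C)CCC[C@H](C)CCC[C@H](C)CCCC(C)C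
A1 | direct plan | (3R,7R,11R)-1-iodo-3,7,11,15-tetramethylhexadecan-3-ol | ICC[C@](C)(O)CCC[C@H](C)CCC[C@H](C)CCCC(C)C
A2 | direct plan | 1-(benzyloxy)-3-bromo-5-methylbenzene | Cc1cc(Br)cc(OCc2ccccc2)c1
A3 | direct plan | (3R,7R,11R)-1-[3-(benzyloxy)-5-methylphenyl]-3,7,11,15-tetramethylhexadecan-3-ol | Cc1cc(OCc2ccccc2)cc(CC[C@](C)(O)CCC[C@H](C)CCC[C@H](C)CCCC(C)C)c1
A4 | direct plan | (3R,7R,11R)-1-[5-(benzyloxy)-2-bromo-3-methylphenyl]-3,7,11,15-tetramethylhexadecan-3-ol | Cc1cc(OCc2ccccc2)cc(CC[C@](C)(O)CCC[C@H](C)CCC[C@H](C)CCCC(C)C)c1Br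
A5 | direct plan | (2R)-6-(benzyloxy)-2,8-dimethyl-2-[(4R,8R)-4,8,12-trimethyltridecyl]chromane | Cc1cc(OCc2ccccc2)cc2c1O[C@](C)(CCC[C@H](C)CCC[C@H](C)CCCC(C)C)CC2
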